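**Retrosynthetic overview**
- Kwakhurin (7,2',4'-trihydroxy-5'-methoxy-6'-prenylisoflavone, no stereocentre) comes from fluoride desilylation of its tris(triisopropylsilyl) ether, whose prenyl group is made by cross-metathesis of a 6'-allyl group with 2-methyl-2-butene.
- Key disconnection C4–C4a: ring C is closed by Tf2O/2-chloropyridine activation of a 3-aryloxy-2-arylacrylamide. The route rests on C4a lying para to the 7-oxygen and ortho to O1, which makes it the most nucleophilic carbon of the resorcinol-derived aryl vinyl ether (ring A).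
- O1–C2 bond: addition–elimination of 3-(triisopropylsilyloxy)phenol on the enol tosylate of the α-formylated ring B arylacetic dimethylamide.
- Ring B from 2,4-bis(benzyloxy)benzaldehyde: Baeyer–Villiger (CHO becomes the 5'-oxygen), O-allylation, Vilsmeier formylation at C1', Claisen shift of allyl to C6', O-methylation, one-carbon homologation to the acetamide, then benzyl-to-silyl exchange.
- Ring order: rings A and B are bought as benzene rings; ring C is the only ring formed (step 16).

Key step: step 16

Remark: 2,4-bis(benzyloxy)benzaldehyde is taken as a catalogue compound; all 3-substituted acrylamides are E/Z mixtures and are used as such; isoflavone numbering (O1, C2–C4, C4a, C5–C8, C8a, ring B primed) is used.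

**Step 1**
Reactants: 1 2,4-bis(benzyloxy)benzaldehyde
Product: 3 2,4-bis(benzyloxy)phenol, via 2,4-bis(benzyloxy)phenyl formate 2 (not isolated)
Conditions: mCPBA, CH2Cl2, 0 °C to rt; then MeOH, cat. K2CO3, 0 °C
Reagents that add atoms: mCPBA, O=C(OO)c1cccc(Cl)c1
Why: Baeyer–Villiger (Dakin-type) oxidation of an ortho,para-dialkoxybenzaldehyde should proceed with aryl migration to the aryl formate, which mild methanolysis cleaves while the benzyl ethers stay untouched.

**Step 2**
Reactants: 3 2,4-bis(benzyloxy)phenol; 4 allyl bromide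
Product: 5 1-(allyloxy)-2,4-bis(benzyloxy)benzene
Conditions: K2CO3, acetone, reflux
Reagents that add atoms: none
Why: Williamson etherification of the only free phenol with a reactive allylic halide.

**Step 3**
Reactants: 5 1-(allyloxy)-2,4-bis(benzyloxy)benzene
Product: 7 5-(allyloxy)-2,4-bis(benzyloxy)benzaldehyde, via aryl methyleneiminium chloride 6 (not isolated)
Conditions: POCl3, DMF, 0 to 60 °C; then H2O, 0 °C to rt
Reagents that add atoms: N,N-dimethylformamide, CN(C)C=O; water, O
Why: Vilsmeier–Haack formylation should go to the unhindered ring carbon that is para to one benzyloxy group and ortho to the other (the future C1'), as 1,2,4-trialkoxybenzenes give 2,4,5-trialkoxybenzaldehydes, and the allyl and benzyl ethers tolerate the reagent.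

**Step 4**
Reactants: 7 5-(allyloxy)-2,4-bis(benzyloxy)benzaldehyde
Product: 8 2-allyl-4,6-bis(benzyloxy)-3-hydroxybenzaldehyde
Conditions: N,N-diethylaniline, 190 °C, argon
Reagents that add atoms: none
Why: Aromatic Claisen [3,3] rearrangement can deliver the allyl group only to the one free ortho carbon (the future C6', between the oxygen and the formyl-bearing carbon), because the other ortho position carries a benzyloxy group, and tautomerisation gives the phenol.

**Step 5**
Reactants: 8 2-allyl-4,6-bis(benzyloxy)-3-hydroxybenzaldehyde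
Product: 9 2-allyl-4,6-bis(benzyloxy)-3-methoxybenzaldehyde
Conditions: MeI, K2CO3, DMF, rt
Reagents that add atoms: iodomethane, CI
Why: Williamson methylation of the single free phenol fixes the 5'-methoxy group with no silyl group nearby that could migrate.

**Step 6**
Reactants: 9 2-allyl-4,6-bis(benzyloxy)-3-methoxybenzaldehyde
Product: 10 2-allyl-4,6-bis(benzyloxy)-3-methoxy-1-(2-methoxyvinyl)benzene (E/Z mixture)
Conditions: Ph3P(CH2OMe)Cl, KOtBu, THF, 0 °C to rt
Reagents that add atoms: (methoxymethyl)triphenylphosphonium chloride, COC[P+](c1ccccc1)(c1ccccc1)c1ccccc1.[Cl-]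
Why: Wittig methoxymethylenation with a reactive, small ylide should tolerate the two ortho substituents of the non-enolisable aldehyde.

**Step 7**
Reactants: 10 2-allyl-4,6-bis(benzyloxy)-3-methoxy-1-(2-methoxyvinyl)benzene
Product: 11 2-[2-allyl-4,6-bis(benzyloxy)-3-methoxyphenyl]acetaldehyde
Conditions: 2 M aq. HCl, THF, 40 °C
Reagents that add atoms: water, O
Why: Acid hydrolysis of the enol ether (protonation at the benzylic carbon, water addition, loss of methanol) gives the homologated aldehyde, and benzyl ethers and the terminal alkene are stable to dilute acid.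

**Step 8**
Reactants: 11 2-[2-allyl-4,6-bis(benzyloxy)-3-methoxyphenyl]acetaldehyde
Product: 12 2-[2-allyl-4,6-bis(benzyloxy)-3-methoxyphenyl]acetic acid
Conditions: NaClO2, NaH2PO4, H2O2, MeCN/H2O, 0 to 10 °C
Reagents that add atoms: sodium chlorite, [Na+].[O-]Cl=O
Why: Pinnick (chlorite) oxidation is selective for the aldehyde, and hydrogen peroxide as hypochlorite scavenger should keep the electron-rich ring and the allyl alkene free of chlorination.

**Step 9**
Reactants: 12 2-[2-allyl-4,6-bis(benzyloxy)-3-methoxyphenyl]acetic acid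
Product: 14 2-[2-allyl-4,6-bis(benzyloxy)-3-methoxyphenyl]-N,N-dimethylacetamide, via acyl imidazolide 13 (not isolated)
Conditions: 1,1'-carbonyldiimidazole, THF, rt; then Me2NH (2 M in THF), rt
Reagents that add atoms: dimethylamine, CNC
Why: Amide formation through the acyl imidazolide is a mild acyl substitution that needs no acid chloride and leaves the alkene and ethers alone.

**Step 10**
Reactants: 14 2-[2-allyl-4,6-bis(benzyloxy)-3-methoxyphenyl]-N,N-dimethylacetamide
Product: 16 2-(2-allyl-4,6-dihydroxy-3-methoxyphenyl)-N,N-dimethylacetamide, via aryl bis(dichloroborinate) 15 (not isolated)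
Conditions: BCl3 (excess), C6HMe5, CH2Cl2, −78 °C; then MeOH, −78 °C to rt
Reagents that add atoms: none
Why: Lewis-acid debenzylation with pentamethylbenzene as a non-basic benzyl-cation trap at −78 °C should cleave the two aryl benzyl ethers while the aryl methyl ether, the terminal alkene and the tertiary amide survive, which hydrogenolysis could not offer.

**Step 11**
Reactants: 16 2-(2-allyl-4,6-dihydroxy-3-methoxyphenyl)-N,N-dimethylacetamide
Product: 17 2-[2-allyl-3-methoxy-4,6-bis(triisopropylsilyloxy)phenyl]-N,N-dimethylacetamide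
Conditions: TIPSCl, imidazole, cat. DMAP, DMF, 40 °C
Reagents that add atoms: triisopropylsilyl chloride, CC(C)[Si](Cl)(C(C)C)C(C)C
Why: Imidazole-mediated silylation of both phenols installs the bulky, non-nucleophilic oxygen protection only after the 5'-oxygen is methylated, so no phenoxide ever sits next to a silyl ether.

**Step 12**
Reactants: 17 2-[2-allyl-3-methoxy-4,6-bis(triisopropylsilyloxy)phenyl]-N,N-dimethylacetamide
Product: 18 2-[2-allyl-3-methoxy-4,6-bis(triisopropylsilyloxy)phenyl]-3-hydroxy-N,N-dimethylacrylamide (enol of the α-formyl amide; E/Z mixture)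
Conditions: LiN(iPr)2 (2.2 equiv), THF, −78 °C; HCO2Et, −78 to 0 °C; aq. NH4Cl
Reagents that add atoms: ethyl formate, CCOC=O
Why: Claisen-type C-formylation of the amide enolate with a small formate ester gives the hydrogen-bonded enol, the amide α-protons being far more acidic than the allylic–benzylic CH2.

**Step 13**
Reactants: 18 2-[2-allyl-3-methoxy-4,6-bis(triisopropylsilyloxy)phenyl]-3-hydroxy-N,N-dimethylacrylamide
Product: 19 2-[2-allyl-3-methoxy-4,6-bis(triisopropylsilyloxy)phenyl]-3-(dimethylamino)-3-oxoprop-1-en-1-yl 4-methylbenzenesulfonate (enol tosylate; E/Z mixture)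
Conditions: TsCl, Et3N, cat. N-methylimidazole, CH2Cl2, 0 °C
Reagents that add atoms: 4-toluenesulfonyl chloride, Cc1ccc(S(=O)(=O)Cl)cc1
Why: O-Sulfonylation of the acidic enol (a vinylogous acid) turns the β-oxygen into a leaving group for vinylic substitution.

**Step 14**
Reactants: 20 resorcinol
Product: 21 3-(triisopropylsilyloxy)phenol
Conditions: TIPSCl (1 equiv), resorcinol (3 equiv), imidazole, DMF, 0 °C to rt
Reagents that add atoms: triisopropylsilyl chloride, CC(C)[Si](Cl)(C(C)C)C(C)C
Why: Statistical monosilylation with excess diol should favour the mono-ether, and unreacted resorcinol is removed by aqueous extraction.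

**Step 15**
Reactants: 19 enol tosylate; 21 3-(triisopropylsilyloxy)phenol
Product: 22 N,N-dimethyl 2-[2-allyl-3-methoxy-4,6-bis(triisopropylsilyloxy)phenyl]-3-[3-(triisopropylsilyloxy)phenoxy]acrylamide (E/Z mixture)
Conditions: Cs2CO3, anhydrous MeCN, 40 °C
Reagents that add atoms: none
Why: Addition–elimination (nucleophilic vinylic substitution) of the phenoxide at the β-carbon of the β-sulfonyloxy acrylamide forms the O1–C2 bond, and the alkene geometry is of no concern for the next step.

**Step 16**
Reactants: 22 N,N-dimethyl 2-[2-allyl-3-methoxy-4,6-bis(triisopropylsilyloxy)phenyl]-3-[3-(triisopropylsilyloxy)phenoxy]acrylamide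
Product: 25 6'-allyl-5'-methoxy-7,2',4'-tris(triisopropylsilyloxy)isoflavone, via O-triflyl iminium triflate 23 (not isolated), via 4-(dimethylamino)chromenylium triflate 24 (not isolated)
Conditions: Tf2O, 2-chloropyridine, CH2Cl2, −78 °C to rt; then aq. NaHCO3, THF, rt
Reagents that add atoms: water, O
Why: Tf2O O-triflylates the tertiary amide, with 2-chloropyridine buffering the acid without quenching the electrophile, to an O-triflyl iminium ion that is delocalised through C3=C2 onto the aryloxy oxygen, so the C2–C3 bond can rotate and both alkene isomers converge; ring A then attacks the iminium carbon with C4a, loses a proton and triflate to give the 4-(dimethylamino)chromenylium salt, and water supplies the C4 ketone with loss of dimethylamine. The closest known reaction type is Tf2O/2-halopyridine amide activation with intramolecular Friedel–Crafts closure (Vilsmeier–Haack and Bischler–Napieralski type), together with the acid cyclisation of 3-aryloxyacrylic acids to chromones. Ring C closes in a 6-exo-trig mode at the iminium carbon, forming the C4–C4a bond. No stereocentre is formed. The step needs attack para and not ortho to the ring A silyloxy group, which para activation and the crowding of the carbon between the two oxygens should secure, and it needs ring A to win over ring B, which is secured because a ring B carbon could only close a four-membered ring and the bulky silyl ether on the 2'-oxygen is a poor nucleophile. The allyl group is carried instead of prenyl because a monosubstituted alkene is too weak a nucleophile to trap the cation.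

**Step 17**
Reactants: 25 6'-allyl-5'-methoxy-7,2',4'-tris(triisopropylsilyloxy)isoflavone; 26 2-methyl-2-butene
Product: 27 5'-methoxy-6'-(3-methylbut-2-enyl)-7,2',4'-tris(triisopropylsilyloxy)isoflavone
Conditions: second-generation Grubbs catalyst RuCl2(=CHPh)(H2IMes)(PCy3) (5 mol%), 26 in excess, CH2Cl2, 40 °C, sealed tube
Reagents that add atoms: none
Why: Olefin cross-metathesis of a terminal allylarene with excess 2-methyl-2-butene is the standard allyl-to-prenyl conversion, and the electron-poor trisubstituted C2=C3 bond of the chromone should not take part.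

**Step 18**
Reactants: 27 5'-methoxy-6'-(3-methylbut-2-enyl)-7,2',4'-tris(triisopropylsilyloxy)isoflavone
Product: 28 kwakhurin
Conditions: tetrabutylammonium fluoride, AcOH (1:1, 3.5 equiv each), THF, 0 °C to rt
Reagents that add atoms: none
Why: Fluoride cleavage of the three aryl silyl ethers, buffered with acetic acid so that the chromone is not opened by phenoxide or fluoride base, leaves the prenyl group and the methyl ether untouched.

**Compound list**
1 | 2,4-bis(benzyloxy)benzaldehyde | O=Cc1ccc(OCc2ccccc2)cc1OCc1ccccc1 | starting material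
2 | 2,4-bis(benzyloxy)phenyl formate | O=COc1ccc(OCc2ccccc2)cc1OCc1ccccc1 | intermediate
3 | 2,4-bis(benzyloxy)phenol | Oc1ccc(OCc2ccccc2)cc1OCc1ccccc1 | intermediate
4 | allyl bromide | C=CCBr | starting material
5 | 1-(allyloxy)-2,4-bis(benzyloxy)benzene | C=CCOc1ccc(OCc2ccccc2)cc1OCc1ccccc1 | intermediate
6 | N-{[5-(allyloxy)-2,4-bis(benzyloxy)phenyl]methylidene}-N-methylmethanaminium chloride | C=CCOc1cc(C=[N+](C)C)c(OCc2ccccc2)cc1OCc1ccccc1.[Cl-] | intermediate
7 | 5-(allyloxy)-2,4-bis(benzyloxy)benzaldehyde | C=CCOc1cc(C=O)c(OCc2ccccc2)cc1OCc1ccccc1 | intermediate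
8 | 2-allyl-4,6-bis(benzyloxy)-3-hydroxybenzaldehyde | C=CCc1c(O)c(OCc2ccccc2)cc(OCc2ccccc2)c1C=O | intermediate
9 | 2-allyl-4,6-bis(benzyloxy)-3-methoxybenzaldehyde | C=CCc1c(OC)c(OCc2ccccc2)cc(OCc2ccccc2)c1C=O | intermediate
10 | 2-allyl-4,6-bis(benzyloxy)-3-methoxy-1-(2-methoxyvinyl)benzene (E/Z mixture) | C=CCc1c(OC)c(OCc2ccccc2)cc(OCc2ccccc2)c1C=COC | intermediate
11 | 2-[2-allyl-4,6-bis(benzyloxy)-3-methoxyphenyl]acetaldehyde | C=CCc1c(OC)c(OCc2ccccc2)cc(OCc2ccccc2)c1CC=O | intermediate
12 | 2-[2-allyl-4,6-bis(benzyloxy)-3-methoxyphenyl]acetic acid | C=CCc1c(OC)c(OCc2ccccc2)cc(OCc2ccccc2)c1CC(=O)O | intermediate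
13 | 2-[2-allyl-4,6-bis(benzyloxy)-3-methoxyphenyl]-1-(imidazol-1-yl)ethanone (acyl imidazolide) | C=CCc1c(OC)c(OCc2ccccc2)cc(OCc2ccccc2)c1CC(=O)n1ccnc1 | intermediate
14 | 2-[2-allyl-4,6-bis(benzyloxy)-3-methoxyphenyl]-N,N-dimethylacetamide | C=CCc1c(OC)c(OCc2ccccc2)cc(OCc2ccccc2)c1CC(=O)N(C)C | intermediate
15 | 2-{2-allyl-4,6-bis[(dichloroboryl)oxy]-3-methoxyphenyl}-N,N-dimethylacetamide | C=CCc1c(OC)c(OB(Cl)Cl)cc(OB(Cl)Cl)c1CC(=O)N(C)C | intermediate
16 | 2-(2-allyl-4,6-dihydroxy-3-methoxyphenyl)-N,N-dimethylacetamide | C=CCc1c(OC)c(O)cc(O)c1CC(=O)N(C)C | intermediate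
17 | 2-[2-allyl-3-methoxy-4,6-bis(triisopropylsilyloxy)phenyl]-N,N-dimethylacetamide | C=CCc1c(OC)c(O[Si](C(C)C)(C(C)C)C(C)C)cc(O[Si](C(C)C)(C(C)C)C(C)C)c1CC(=O)N(C)C | intermediate
18 | 2-[2-allyl-3-methoxy-4,6-bis(triisopropylsilyloxy)phenyl]-3-hydroxy-N,N-dimethylacrylamide (E/Z mixture) | C=CCc1c(OC)c(O[Si](C(C)C)(C(C)C)C(C)C)cc(O[Si](C(C)C)(C(C)C)C(C)C)c1C(=CO)C(=O)N(C)C | intermediate
19 | 2-[2-allyl-3-methoxy-4,6-bis(triisopropylsilyloxy)phenyl]-3-(dimethylamino)-3-oxoprop-1-en-1-yl 4-methylbenzenesulfonate (E/Z mixture) | C=CCc1c(OC)c(O[Si](C(C)C)(C(C)C)C(C)C)cc(O[Si](C(C)C)(C(C)C)C(C)C)c1C(=COS(=O)(=O)c1ccc(C)cc1)C(=O)N(C)C | intermediate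
20 | resorcinol | Oc1cccc(O)c1 | starting material
21 | 3-(triisopropylsilyloxy)phenol | Oc1cccc(O[Si](C(C)C)(C(C)C)C(C)C)c1 | intermediate
22 | N,N-dimethyl 2-[2-allyl-3-methoxy-4,6-bis(triisopropylsilyloxy)phenyl]-3-[3-(triisopropylsilyloxy)phenoxy]acrylamide (E/Z mixture) | CN(C)C(=O)C(=COc1cccc(O[Si](C(C)C)(C(C)C)C(C)C)c1)c1c(CC=C)c(OC)c(O[Si](C(C)C)(C(C)C)C(C)C)cc1O[Si](C(C)C)(C(C)C)C(C)C | intermediate
23 | O-triflyl iminium triflate of 22 | C[N+](C)=C(OS(=O)(=O)C(F)(F)F)C(=COc1cccc(O[Si](C(C)C)(C(C)C)C(C)C)c1)c1c(CC=C)c(OC)c(O[Si](C(C)C)(C(C)C)C(C)C)cc1O[Si](C(C)C)(C(C)C)C(C)C.[O-]S(=O)(=O)C(F)(F)F | intermediate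
24 | 3-[2-allyl-3-methoxy-4,6-bis(triisopropylsilyloxy)phenyl]-4-(dimethylamino)-7-(triisopropylsilyloxy)chromenylium triflate | C[N+](C)=C1C(c2c(CC=C)c(OC)c(O[Si](C(C)C)(C(C)C)C(C)C)cc2O[Si](C(C)C)(C(C)C)C(C)C)=COc2cc(O[Si](C(C)C)(C(C)C)C(C)C)ccc21.[O-]S(=O)(=O)C(F)(F)F | intermediate
25 | 6'-allyl-5'-methoxy-7,2',4'-tris(triisopropylsilyloxy)isoflavone | C=CCc1c(OC)c(O[Si](C(C)C)(C(C)C)C(C)C)cc(O[Si](C(C)C)(C(C)C)C(C)C)c1-c1coc2cc(O[Si](C(C)C)(C(C)C)C(C)C)ccc2c1=O | intermediate
26 | 2-methyl-2-butene | CC=C(C)C | starting material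
27 | 5'-methoxy-6'-(3-methylbut-2-enyl)-7,2',4'-tris(triisopropylsilyloxy)isoflavone | CC(C)=CCc1c(OC)c(O[Si](C(C)C)(C(C)C)C(C)C)cc(O[Si](C(C)C)(C(C)C)C(C)C)c1-c1coc2cc(O[Si](C(C)C)(C(C)C)C(C)C)ccc2c1=O | intermediate
28 | kwakhurin | COc1c(O)cc(O)c(-c2coc3cc(O)ccc3c2=O)c1CC=C(C)C | target

**Step count**
Total step count: 18. Longest linear sequence: 17 steps (steps 1–13 and 15–18; step 14 is the one-step side branch).

**Three steps most likely to fail**

Step 16. The activated amide may be captured by the 2'-silyloxy oxygen in a five-membered closure with silyl loss, ring A may attack through the carbon between its two oxygens, or silyl ethers may be lost to triflic acid. The fallback closes the same C4–C4a bond by an anionic Parham-type acylation, setting out from 19 and 21 and returning at 25. Compound 21 would be brominated ortho to the hydroxyl and para to the silyloxy group (NBS, cat. iPr2NH, CH2Cl2, 0 °C) to give 2-bromo-5-(triisopropylsilyloxy)phenol F1. F1 would displace the tosylate of 19 (Cs2CO3, MeCN, 40 °C) to give N,N-dimethyl 2-[2-allyl-3-methoxy-4,6-bis(triisopropylsilyloxy)phenyl]-3-[2-bromo-5-(triisopropylsilyloxy)phenoxy]acrylamide F2. Bromine–lithium exchange (tert-butyllithium, THF, −100 to −78 °C) would give an aryllithium whose position is fixed by the bromide; in the Z isomer it adds to the amide carbonyl, and aqueous work-up expels dimethylamine to give 25. The E isomer would be recycled by phenoxide-catalysed equilibration.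

Step 15. The phenoxide may attack sulfur of the tosylate and return the enolate, may add too slowly to the twisted and weakly electrophilic acrylamide, or silyl groups may be exchanged between phenoxides. The fallback replaces vinylic substitution by a metal-catalysed C–O coupling, setting out from 18 and returning at 22. Compound 18 would be converted (PhNTf2, Et3N, CH2Cl2, 0 °C) to 2-[2-allyl-3-methoxy-4,6-bis(triisopropylsilyloxy)phenyl]-3-(dimethylamino)-3-oxoprop-1-en-1-yl trifluoromethanesulfonate F3. F3 would be coupled with 21 (Pd2(dba)3, 2-(di-tert-butylphosphino)biphenyl, K3PO4, toluene, 80 °C) to give 22.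

Step 12. Acylation of the hindered enolate may be incomplete or go on oxygen, or the base may deprotonate the allylic–benzylic CH2 instead. The fallback avoids a preformed enolate, setting out from 17 and returning at 18. Compound 17 would be heated with tert-butoxybis(dimethylamino)methane (neat, 110 °C) to give 2-[2-allyl-3-methoxy-4,6-bis(triisopropylsilyloxy)phenyl]-3-(dimethylamino)-N,N-dimethylacrylamide F4. Mild hydrolysis of F4 (1 M aq. HCl, THF, rt) would release the enol 18.

**Further compounds**
F1 | step 16 | 2-bromo-5-(triisopropylsilyloxy)phenol | Oc1cc(O[Si](C(C)C)(C(C)C)C(C)C)ccc1Br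
F2 | step 16 | N,N-dimethyl 2-[2-allyl-3-methoxy-4,6-bis(triisopropylsilyloxy)phenyl]-3-[2-bromo-5-(triisopropylsilyloxy)phenoxy]acrylamide (E/Z mixture) | CN(C)C(=O)C(=COc1cc(O[Si](C(C)C)(C(C)C)C(C)C)ccc1Br)c1c(CC=C)c(OC)c(O[Si](C(C)C)(C(C)C)C(C)C)cc1O[Si](C(C)C)(C(C)C)C(C)C
F3 | step 15 | 2-[2-allyl-3-methoxy-4,6-bis(triisopropylsilyloxy)phenyl]-3-(dimethylamino)-3-oxoprop-1-en-1-yl trifluoromethanesulfonate (E/Z mixture) | C=CCc1c(OC)c(O[Si](C(C)C)(C(C)C)C(C)C)cc(O[Si](C(C)C)(C(C)C)C(C)C)c1C(=COS(=O)(=O)C(F)(F)F)C(=O)N(C)C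
F4 | step 12 | 2-[2-allyl-3-methoxy-4,6-bis(triisopropylsilyloxy)phenyl]-3-(dimethylamino)-N,N-dimethylacrylamide (E/Z mixture) | C=CCc1c(OC)c(O[Si](C(C)C)(C(C)C)C(C)C)cc(O[Si](C(C)C)(C(C)C)C(C)C)c1C(=CN(C)C)C(=O)N(C)C
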